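## Structural features

- The target joins a fully substituted phloroglucinol ring (two formyl groups, three hydroxyls) through the benzylic methine C9′, which also carries an isobutyl group, to C1 of a trans-fused eudesmane-type decalin (ring A: C1–C5, C10; ring B: C5–C10).
- The decalin has five stereocentres: quaternary C10 with the angular methyl, C5–H trans to it, the C1 side chain trans to the methyl and therefore axial, C4 with an axial tertiary hydroxyl cis to the angular methyl and an equatorial methyl, and C7 with an equatorial 2-hydroxypropan-2-yl group.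
- C9′, C1 and C10 are contiguous, so the exocyclic stereocentre sits next to a tertiary carbon that itself adjoins a quaternary one; the C9′–aryl bond is the most congested bond of the molecule.
- Fragile groups are the two tertiary alcohols (ionisation and dehydration under acid, above all the axial C4–OH), the formyl groups (reduction, condensation) and the electron-rich free triphenol (oxidation).
- The real difficulty is the C9′/C1/C10 triad in the correct relation to C5 and C7, together with a double formylation that must avoid acid.
- The feature exploited by the key step: apart from C10, ring B holds only C5 (next to the C4 carbonyl) and C7 (next to an ester carbonyl). Ring B can therefore be closed between C5 and C6 after a methyl group has been placed on C10 anti to the C1 substituent.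
- The C4 ketone and C7 ester that remain are exactly the carbonyls from which the two tertiary carbinols are made.

## Logic of the disconnections

**25 ⇒ 24.** The three phenolic O–H bonds and the two C–H bonds of the isopropyl terminus are traced back to three benzyl ethers and a 1,1-disubstituted alkene. The free formylated triphenol should appear only once, at the end. One neutral operation removes every temporary group. The demand is that hydrogenation stops before the formyl groups are touched.

**24 ⇒ 22 (through 23).** The two aryl–CHO bonds are cut to aryl–Br bonds. Formylation through aryllithium centres is chosen because acid-mediated formylations would ionise the tertiary alcohols. The aldehydes are thereby absent from all earlier carbonyl chemistry. The forward step needs a double halogen–metal exchange on a hexasubstituted ring that also carries two alkoxides.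

**22 ⇒ 21 ⇒ 20.** The C=CH2 bond is cut to a methyl ketone and the two C–Br bonds to C–H. The methyl ketone is what a conjugate addition leaves behind, and methylenation turns it into the isobutyl terminus. Bromination is placed before the alkene exists, so it only has to distinguish an activated arene from a ketone.

**20 ⇒ 17 + 19 (19 ⇒ 18).** The C9′–aryl bond is cut. This splits the molecule into two halves of similar size and lets C9′ be set by 1,2-induction from C1 in a conjugate addition. The forward step needs a hindered 2,6-dioxygenated aryl nucleophile to add to one face of an enone in the presence of two free tertiary hydroxyls.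

**17 ⇒ 15 + 16.** The C9′=C double bond is cut by an olefination transform. The side chain shrinks to a formyl group on C1. The demand is a mild, E-selective olefination that does not epimerise C1, which is α to the aldehyde.

**15 ⇒ 14 ⇒ 13.** The oxidation level of the C1 carbon is lowered and the O–benzyl bond restored. A benzyl ether is the most robust carrier of this carbon through the organometallic steps before it. The oxidation must select a primary alcohol beside two tertiary ones.

**13 ⇒ 12.** Three C–CH3 bonds are cut (one at C4, two at the carbinol carbon on C7). Both tertiary alcohols come from carbonyl groups, and the C4 stereocentre disappears. The forward addition must attack C4 along the equatorial trajectory and must not enolise toward C5.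

**12 ⇒ 10 (through 11).** The C10–CH3 and C5–C6 bonds are cut. Ring B, the quaternary centre and two epimerisable centres go, leaving a monocyclic enone with a single stereocentre. The demands are methyl delivery anti to the C1 group, attack at the enone and not at the acrylate, and a thermodynamic preference for the trans-fused product.

**10 ⇒ 9 ⇒ 8.** The bond between C7 and the ester carbon is cut (carbonylation transform), then the alkyne C–H back to C–Si. An acrylate cannot be carried through the organometallic attachment of the chain, whereas a silylated terminal alkyne can. The forward step must be a Markovnikov-selective alkoxycarbonylation that tolerates the enone.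

**8 ⇒ 5 + 6 (through 7).** The C10–C9 bond is cut. The chain is attached to the β-carbon by conjugate addition, and the regiodefined enol ether is re-oxidised to the enone. The existing stereocentre is not involved.

**5 ⇒ 4 ⇒ 3.** The C5=C10 double bond is removed, which reveals a prochiral 4-substituted cyclohexanone. The single stereocentre is created by differentiating two enantiotopic α-methylene groups. This is preferred to alkylating a 3-alkoxyenone enolate with carbonyl transposition, because no dependable enantioselective version of that alkylation can be claimed. The demand is a chiral base of high selectivity.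

**3 ⇒ 1 + 2.** The O–CH2Ph bond is cut. The forward step needs non-basic benzylation in the presence of an enolisable ketone.

## Other disconnections considered

**Alternative 1:**
- **Cut.** C5–C10 and C1–C2, which opens rings A and B at once to the acyclic triene A2.
- **Forward key step.** The Z-configured β-methyl enoate of A2 (C10=C1) would add across its 2-silyloxydiene (C5=C4–C3=C2) in an intramolecular Diels–Alder reaction to give the bicyclic silyl enol ether A1.
- **In its favour.** Two rings, the quaternary centre and the trans relation between C1 and the angular methyl arise in one stereospecific event. C7 with its protected carbinol is present from the start and comes from the chiral pool. The ring fusion is set kinetically and not by equilibration. On these three points it is the equal or the better of the chosen plan.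
- **Against it here.** The dienophile is a β,β-disubstituted, singly activated alkene that must form a quaternary carbon, so high temperatures are to be expected. The geometries of the trisubstituted enoate and of the silyloxydiene must both be made and kept pure. The endo/exo preference that decides trans against cis fusion cannot be predicted with confidence. Two acid-labile silyl groups must survive the heating.
- **Comparison.**
  - Structure: both plans reach a decalin with oxygen at C4 and a one-carbon handle at C1, but A1 needs the same later work at C9′ plus an ester reduction.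
  - Mechanism: a concerted cycloaddition with one uncertain transition-state preference stands against a stepwise ionic sequence whose centres can be corrected by epimerisation.
  - Step economy: about equal up to the decalin.

**Alternative 2:**
- **Cut.** Three bonds of the aromatic ring (C1′–C2′, C2′–C3′, C5′–C6′), so that the arene is built around C9′ from the siloxyalkyne A4 and the cyclobutenone A5.
- **Forward key step.** Heating opens A5 to a vinylketene, which adds to the alkyne of A4. The vinylcyclobutenone so formed opens and recloses by 6π-electrocyclisation, and tautomerisation gives the phenol A3 (Danheiser benzannulation).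
- **In its favour.** No hindered aryl nucleophile has to be forced onto the congested C9′. The cascade is regiospecific and the three oxygens emerge differentiated. On making the C9′–arene connection it is the better plan.
- **Against it here.** C9′ must already be a stereocentre bearing an alkyne, for which the substrate offers no simple control. The siloxyalkyne has to be made on a crowded branched carbon by a multi-step homologation. The cascade needs heat beside two tertiary silyl ethers. Both formyl groups are still missing afterwards, now on a ring with three different oxygen substituents.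
- **Comparison.**
  - Structure: it solves the arene attachment, leaves the decalin untouched and moves the C9′ problem to an earlier, less controllable stage.
  - Mechanism: thermal pericyclic steps against an organocopper addition, with comparable functional-group demands.
  - Step economy: clearly longer.

**Alternative 3:**
- **Cut.** C1–C10 and C2–C3, which detaches ring A as the enone A8 from a monoterpene-derived semicyclic 2-ethoxydiene A7 that already contains ring B.
- **Forward key step.** An intermolecular Diels–Alder reaction of A7 (C3=C4–C5=C10) with A8 would give the bicyclic enol ether A6 carrying the isovaleryl group on C1.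
- **In its favour.** It is the most convergent plan. The side-chain carbons arrive in one piece, C7 comes from the chiral pool, and fewer steps lead to a functionalised decalin. On step economy it is the better.
- **Against it here.** The diene terminus C10 is fully substituted, so a quaternary centre must form intermolecularly against steric resistance and a strained s-cis conformation. Facial selectivity rests on the remote C7 substituent, and the endo/exo preference decides whether the acyl group ends trans to the methyl. The arene would then have to be attached at a hindered ketone carbon and the benzylic oxygen removed with control of C9′, for which no reliable element is at hand. The isopropenyl group needs a selective hydration.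
- **Comparison.**
  - Structure: A6 maps well on the skeleton but sets only C10 and C1. C5 is left to protonation of the enol ether, which makes it the equal of the chosen plan on the ring fusion.
  - Mechanism: one bimolecular cycloaddition with three selectivity questions against a sequence in which each centre has its own controlling element.
  - Step economy: shorter, at the price of weak control at C10/C1 and none at C9′.

Key step: step 7

Assumption: LiN[(S)-CH(CH3)Ph]2 is taken to discriminate the α-hydrogens of 3 in the sense known for 4-alkylcyclohexanones and so to give (R)-4 (the (R,R)-amide is used if the opposite sense is found); compounds 1, 2, 6, 16 and 18 are taken to be commercial.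

## Route

Step 1
Reactants: 1 4-(hydroxymethyl)cyclohexan-1-one; 2 benzyl 2,2,2-trichloroacetimidate
Product: 3 4-[(benzyloxy)methyl]cyclohexan-1-one
Conditions: 2 (1.3 equiv), TfOH (5 mol %), CH2Cl2/cyclohexane, 0 °C → rt
Reagents that add atoms: none
Why: Acid-catalysed O-benzylation with a trichloroacetimidate transfers the benzyl group without base, so the enolisable ketone is untouched; 3 is still achiral.

Step 2
Reactants: 3 4-[(benzyloxy)methyl]cyclohexan-1-one
Product: 4 {[(4R)-4-[(benzyloxy)methyl]cyclohex-1-en-1-yl]oxy}trimethylsilane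
Conditions: LiN[(S)-CH(CH3)Ph]2 (from the (S,S)-amine hydrochloride and n-BuLi, 2 equiv; LiCl formed in situ), TMSCl (5 equiv, internal quench), THF, −100 °C; Et3N, NaHCO3 work-up
Reagents that add atoms: chlorotrimethylsilane, C[Si](C)(C)Cl
Why: Enantioselective deprotonation of a prochiral 4-substituted cyclohexanone by a C2-symmetric chiral lithium amide with in situ silylation; the base removes one of the two enantiotopic axial α-hydrogens of the chair with equatorial CH2OBn, which makes the ring carbon bearing CH2OBn (the future C1) R. Should the enantiomeric purity fall short, triol 14 is the intended point for enrichment by crystallisation.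

Step 3
Reactants: 4 {[(4R)-4-[(benzyloxy)methyl]cyclohex-1-en-1-yl]oxy}trimethylsilane
Product: 5 (4R)-4-[(benzyloxy)methyl]cyclohex-2-en-1-one
Conditions: Pd(OAc)2 (10 mol %), O2 (1 atm), DMSO, 25 °C
Reagents that add atoms: none
Why: Saegusa–Ito oxidation; divalent palladium binds the enol carbon and β-hydride elimination can only take the neighbouring ring hydrogen, so the double bond forms on the side fixed in step 2 and the stereocentre is not involved.

Step 4
Reactants: 5 (4R)-4-[(benzyloxy)methyl]cyclohex-2-en-1-one; 6 (4-bromobut-1-yn-1-yl)trimethylsilane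
Product: 8 (4R)-4-[(benzyloxy)methyl]-3-[4-(trimethylsilyl)but-3-yn-1-yl]cyclohex-2-en-1-one, via silyl enol ether 7 (not isolated)
Conditions: 6, Mg, THF, 25 → 40 °C; CuI (10 mol %), LiCl (20 mol %), TMSCl (2 equiv), THF, −78 °C, then 5; NaHCO3 work-up; crude 7, Pd(OAc)2 (1.05 equiv), MeCN, 25 °C
Reagents that add atoms: chlorotrimethylsilane, C[Si](C)(C)Cl (its silyl group is present only in 7)
Why: Copper-catalysed conjugate addition of the Grignard reagent with TMSCl trapping gives the regiodefined enol ether 7 (the chain enters anti to CH2OBn, which is of no consequence afterwards). A second Saegusa–Ito oxidation then removes the hydrogen on the carbon that received the chain and returns the enone with the chain on its β-carbon.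

Step 5
Reactants: 8 (4R)-4-[(benzyloxy)methyl]-3-[4-(trimethylsilyl)but-3-yn-1-yl]cyclohex-2-en-1-one
Product: 9 (4R)-4-[(benzyloxy)methyl]-3-(but-3-yn-1-yl)cyclohex-2-en-1-one
Conditions: TBAF (1.1 equiv), AcOH (1.2 equiv), THF, 0 °C
Reagents that add atoms: none
Why: Fluoride-induced protodesilylation of the alkynylsilane; buffering with acetic acid keeps the medium near neutral so the γ-stereocentre of the enone is not exposed to base.

Step 6
Reactants: 9 (4R)-4-[(benzyloxy)methyl]-3-(but-3-yn-1-yl)cyclohex-2-en-1-one
Product: 10 methyl 4-[(6R)-6-[(benzyloxy)methyl]-3-oxocyclohex-1-en-1-yl]-2-methylidenebutanoate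
Conditions: Pd(OAc)2 (2 mol %), 2-(diphenylphosphino)pyridine (8 mol %), MeSO3H (8 mol %), CO (10 bar), MeOH, 45 °C
Reagents that add atoms: carbon monoxide, [C-]#[O+]; methanol, CO
Why: Palladium-catalysed Markovnikov hydromethoxycarbonylation of a terminal alkyne gives the 2-substituted acrylate directly and without by-product; the acid is held as the pyridinium salt of the ligand, so the enone should not be deconjugated.

Step 7
Reactants: 10 methyl 4-[(6R)-6-[(benzyloxy)methyl]-3-oxocyclohex-1-en-1-yl]-2-methylidenebutanoate
Product: 12 methyl (2S,4aR,5R,8aS)-5-[(benzyloxy)methyl]-4a-methyl-8-oxodecahydronaphthalene-2-carboxylate, via silyl enol ether 11 (not isolated)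
Conditions: Me3Al (1.5 equiv), CuBr (5 mol %), TMSCl (1.5 equiv), THF, 0 → 25 °C; NaHCO3 work-up; crude 11, NaOMe (1.2 equiv), MeOH, 0 → 25 °C
Reagents that add atoms: trimethylaluminium, C[Al](C)C; chlorotrimethylsilane, C[Si](C)(C)Cl (its silyl group is present only in 11)
Why: A methylcopper species generated catalytically from Me3Al and CuBr transfers CH3 to C10 of the ketone-conjugated alkene, and TMSCl captures the enolate as 11 with the double bond fixed at C4=C5; methoxide then releases this enolate, whose carbon C5 adds to the terminal CH2 (C6) of the tethered acrylate. The closest known reaction type is the Michael-initiated ring closure, in which conjugate addition to an enone is followed by intramolecular Michael addition of the enolate to a tethered acceptor. Ring B closes in a 6-(enolexo)-endo-trig mode, since both acrylate carbons end up in the new six-membered ring. C10 is controlled by the C1 stereocentre: A(1,2) strain with the chain on C10 holds CH2OBn pseudoaxial in the half-chair and methyl enters axially on the opposite face, so methyl and CH2OBn become trans. C5 (α to the ketone) and C7 (α to the ester) are set by the methoxide equilibration, which should favour the trans-fused chair–chair decalone with an equatorial ester. The selectivity needed is attack at the enone in the presence of the acrylate; the reagent secures it, because Lewis-acid-assisted copper catalysis with Me3Al engages ketone-conjugated alkenes while 2-alkylacrylates are poor acceptors for it, and the second Michael addition can give a six-membered ring only through C5. Because the trans isomer carries CH2OBn axial its thermodynamic margin is modest, so any C5 epimer is separated and returned to the methoxide equilibration.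

Step 8
Reactants: 12 methyl (2S,4aR,5R,8aS)-5-[(benzyloxy)methyl]-4a-methyl-8-oxodecahydronaphthalene-2-carboxylate
Product: 13 2-[(2S,4aR,5R,8R,8aS)-5-[(benzyloxy)methyl]-8-hydroxy-4a,8-dimethyldecahydronaphthalen-2-yl]propan-2-ol
Conditions: MeMgBr (6 equiv), CeCl3 (3 equiv, anhydrous), THF, −78 → 0 °C; aq NH4Cl
Reagents that add atoms: methylmagnesium bromide, C[Mg]Br
Why: Cerium-mediated Grignard addition suppresses enolisation toward C5; methyl attacks C4 along the equatorial trajectory because the axial one is blocked by the 1,3-diaxial angular methyl. This gives the axial hydroxyl cis to that methyl, and two further equivalents turn the ester into the dimethylcarbinol.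

Step 9
Reactants: 13 2-[(2S,4aR,5R,8R,8aS)-5-[(benzyloxy)methyl]-8-hydroxy-4a,8-dimethyldecahydronaphthalen-2-yl]propan-2-ol
Product: 14 2-[(2S,4aR,5R,8R,8aS)-8-hydroxy-5-(hydroxymethyl)-4a,8-dimethyldecahydronaphthalen-2-yl]propan-2-ol
Conditions: H2 (1 atm), Pd/C (10 wt %), EtOAc/EtOH, 25 °C
Reagents that add atoms: none
Why: Hydrogenolysis of the only benzyl ether; no other reducible group is present at this stage.

Step 10
Reactants: 14 2-[(2S,4aR,5R,8R,8aS)-8-hydroxy-5-(hydroxymethyl)-4a,8-dimethyldecahydronaphthalen-2-yl]propan-2-ol
Product: 15 (1R,4R,4aS,6S,8aS)-4-hydroxy-6-(2-hydroxypropan-2-yl)-4,8a-dimethyldecahydronaphthalene-1-carbaldehyde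
Conditions: TEMPO (10 mol %), PhI(OAc)2 (1.2 equiv), CH2Cl2, 25 °C
Reagents that add atoms: none
Why: Oxoammonium-mediated oxidation selects the primary alcohol, since tertiary alcohols cannot be oxidised; the near-neutral medium protects C1, which is now α to the aldehyde.

Step 11
Reactants: 15 (1R,4R,4aS,6S,8aS)-4-hydroxy-6-(2-hydroxypropan-2-yl)-4,8a-dimethyldecahydronaphthalene-1-carbaldehyde; 16 dimethyl (2-oxopropyl)phosphonate
Product: 17 (3E)-4-[(1S,4R,4aS,6S,8aR)-4-hydroxy-6-(2-hydroxypropan-2-yl)-4,8a-dimethyldecahydronaphthalen-1-yl]but-3-en-2-one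
Conditions: 16 (1.5 equiv), LiCl (1.6 equiv), i-Pr2NEt (1.5 equiv), MeCN, 25 °C
Reagents that add atoms: none
Why: Horner–Wadsworth–Emmons olefination under LiCl/amine conditions gives the E-enone with a weak base at room temperature, which keeps epimerisation at C1 to a minimum; the free tertiary hydroxyls do not interfere.

Step 12
Reactants: 18 1,3,5-tris(benzyloxy)benzene
Product: 19 2-bromo-1,3,5-tris(benzyloxy)benzene
Conditions: NBS (1.0 equiv), CH2Cl2, −78 → 0 °C
Reagents that add atoms: N-bromosuccinimide, O=C1CCC(=O)N1Br
Why: Electrophilic aromatic bromination of a symmetric, strongly activated arene; the three free positions are equivalent and one equivalent at low temperature should stop at the monobromide.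

Step 13
Reactants: 17 (3E)-4-[(1S,4R,4aS,6S,8aR)-4-hydroxy-6-(2-hydroxypropan-2-yl)-4,8a-dimethyldecahydronaphthalen-1-yl]but-3-en-2-one; 19 2-bromo-1,3,5-tris(benzyloxy)benzene
Product: 20 (4R)-4-[(1S,4R,4aS,6S,8aR)-4-hydroxy-6-(2-hydroxypropan-2-yl)-4,8a-dimethyldecahydronaphthalen-1-yl]-4-[2,4,6-tris(benzyloxy)phenyl]butan-2-one
Conditions: 19 (6 equiv), t-BuLi (12 equiv), Et2O, −78 °C; CuI (3 equiv), −40 °C (Ar2CuLi); then 17 in THF, −78 → 0 °C; aq NH4Cl/NH3
Reagents that add atoms: none
Why: Conjugate addition of a diarylcuprate to an acyclic E-enone; C9′ is set by substrate control. In the reactive conformer the C1–H bond eclipses the alkene (A(1,3) strain) and the aryl group enters on the face away from quaternary C10, which corresponds to the required R configuration. The excess reagent absorbs the two tertiary hydroxyls as lithium alkoxides, and the untransferred aryl groups return as 18.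

Step 14
Reactants: 20 (4R)-4-[(1S,4R,4aS,6S,8aR)-4-hydroxy-6-(2-hydroxypropan-2-yl)-4,8a-dimethyldecahydronaphthalen-1-yl]-4-[2,4,6-tris(benzyloxy)phenyl]butan-2-one
Product: 21 (4R)-4-[3,5-dibromo-2,4,6-tris(benzyloxy)phenyl]-4-[(1S,4R,4aS,6S,8aR)-4-hydroxy-6-(2-hydroxypropan-2-yl)-4,8a-dimethyldecahydronaphthalen-1-yl]butan-2-one
Conditions: NBS (2.1 equiv), MeCN, −20 → 0 °C, dark
Reagents that add atoms: N-bromosuccinimide, O=C1CCC(=O)N1Br
Why: Electrophilic bromination of the two remaining ring positions, each flanked by two alkoxy groups, is far faster than α-bromination of the ketone in the absence of acid; it is placed before the alkene is made.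

Step 15
Reactants: 21 (4R)-4-[3,5-dibromo-2,4,6-tris(benzyloxy)phenyl]-4-[(1S,4R,4aS,6S,8aR)-4-hydroxy-6-(2-hydroxypropan-2-yl)-4,8a-dimethyldecahydronaphthalen-1-yl]butan-2-one
Product: 22 2-[(2S,4aR,5S,8R,8aS)-5-{(1R)-1-[3,5-dibromo-2,4,6-tris(benzyloxy)phenyl]-3-methylbut-3-en-1-yl}-8-hydroxy-4a,8-dimethyldecahydronaphthalen-2-yl]propan-2-ol
Conditions: Ph3PCH3Br (4 equiv), KOt-Bu (3.8 equiv), THF, 0 → 25 °C
Reagents that add atoms: methyltriphenylphosphonium bromide, C[P+](c1ccccc1)(c1ccccc1)c1ccccc1.[Br-]
Why: Wittig methylenation of the methyl ketone supplies the last carbon of the isobutyl group; C9′ is β to the carbonyl and cannot epimerise by enolisation, and the ylide is not basic enough to be consumed by the tertiary alcohols.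

Step 16
Reactants: 22 2-[(2S,4aR,5S,8R,8aS)-5-{(1R)-1-[3,5-dibromo-2,4,6-tris(benzyloxy)phenyl]-3-methylbut-3-en-1-yl}-8-hydroxy-4a,8-dimethyldecahydronaphthalen-2-yl]propan-2-ol
Product: 24 5-{(1R)-1-[(1S,4R,4aS,6S,8aR)-4-hydroxy-6-(2-hydroxypropan-2-yl)-4,8a-dimethyldecahydronaphthalen-1-yl]-3-methylbut-3-en-1-yl}-2,4,6-tris(benzyloxy)benzene-1,3-dicarbaldehyde, via dilithioarene dialkoxide 23 (not isolated)
Conditions: t-BuLi (6.5 equiv), THF, −78 °C; DMF (8 equiv), −78 → 0 °C; aq NH4Cl
Reagents that add atoms: N,N-dimethylformamide, CN(C)C=O; tert-butyllithium, [Li]C(C)(C)C (its lithium is present only in 23)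
Why: After deprotonation of the two hydroxyls, bromine–lithium exchange at both positions gives aryllithium centres that are each stabilised by two flanking alkoxy groups; formylation with DMF gives tetrahedral adducts that collapse to the dialdehyde only on work-up. No acid touches the tertiary alcohols.

Step 17
Reactants: 24 5-{(1R)-1-[(1S,4R,4aS,6S,8aR)-4-hydroxy-6-(2-hydroxypropan-2-yl)-4,8a-dimethyldecahydronaphthalen-1-yl]-3-methylbut-3-en-1-yl}-2,4,6-tris(benzyloxy)benzene-1,3-dicarbaldehyde
Product: 25 5-{(1R)-1-[(1S,4R,4aS,6S,8aR)-4-hydroxy-6-(2-hydroxypropan-2-yl)-4,8a-dimethyldecahydronaphthalen-1-yl]-3-methylbutyl}-2,4,6-trihydroxybenzene-1,3-dicarbaldehyde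
Conditions: H2 (1 atm), Pd/C (10 wt %), EtOAc, 25 °C, stopped after uptake of 4 equiv
Reagents that add atoms: none
Why: Heterogeneous hydrogenation saturates the 1,1-disubstituted alkene (no new stereocentre) and hydrogenolyses the three aryl benzyl ethers; as the phenols are released the formyl groups become hydrogen-bonded vinylogous acids and should resist reduction.

## Compound list

1 | 4-(hydroxymethyl)cyclohexan-1-one | O=C1CCC(CO)CC1 | starting material
2 | benzyl 2,2,2-trichloroacetimidate | N=C(OCc1ccccc1)C(Cl)(Cl)Cl | starting material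
3 | 4-[(benzyloxy)methyl]cyclohexan-1-one | O=C1CCC(COCc2ccccc2)CC1 | intermediate
4 | {[(4R)-4-[(benzyloxy)methyl]cyclohex-1-en-1-yl]oxy}trimethylsilane | C[Si](C)(C)OC1=CC[C@H](COCc2ccccc2)CC1 | intermediate
5 | (4R)-4-[(benzyloxy)methyl]cyclohex-2-en-1-one | O=C1C=C[C@H](COCc2ccccc2)CC1 | intermediate
6 | (4-bromobut-1-yn-1-yl)trimethylsilane | C[Si](C)(C)C#CCCBr | starting material
7 | {[(3S,4R)-4-[(benzyloxy)methyl]-3-[4-(trimethylsilyl)but-3-yn-1-yl]cyclohex-1-en-1-yl]oxy}trimethylsilane | C[Si](C)(C)OC1=C[C@@H](CCC#C[Si](C)(C)C)[C@H](COCc2ccccc2)CC1 | intermediate (not isolated)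
8 | (4R)-4-[(benzyloxy)methyl]-3-[4-(trimethylsilyl)but-3-yn-1-yl]cyclohex-2-en-1-one | O=C1C=C(CCC#C[Si](C)(C)C)[C@H](COCc2ccccc2)CC1 | intermediate
9 | (4R)-4-[(benzyloxy)methyl]-3-(but-3-yn-1-yl)cyclohex-2-en-1-one | O=C1C=C(CCC#C)[C@H](COCc2ccccc2)CC1 | intermediate
10 | methyl 4-[(6R)-6-[(benzyloxy)methyl]-3-oxocyclohex-1-en-1-yl]-2-methylidenebutanoate | O=C1C=C(CCC(=C)C(=O)OC)[C@H](COCc2ccccc2)CC1 | intermediate
11 | methyl 4-[(1R,6R)-6-[(benzyloxy)methyl]-1-methyl-3-(trimethylsilyloxy)cyclohex-2-en-1-yl]-2-methylidenebutanoate | C[Si](C)(C)OC1=C[C@](C)(CCC(=C)C(=O)OC)[C@H](COCc2ccccc2)CC1 | intermediate (not isolated)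
12 | methyl (2S,4aR,5R,8aS)-5-[(benzyloxy)methyl]-4a-methyl-8-oxodecahydronaphthalene-2-carboxylate | c1ccccc1COC[C@@H]1CCC(=O)[C@H]2C[C@@H](C(=O)OC)CC[C@]12C | intermediate
13 | 2-[(2S,4aR,5R,8R,8aS)-5-[(benzyloxy)methyl]-8-hydroxy-4a,8-dimethyldecahydronaphthalen-2-yl]propan-2-ol | c1ccccc1COC[C@@H]1CC[C@@](C)(O)[C@H]2C[C@@H](C(C)(C)O)CC[C@]12C | intermediate
14 | 2-[(2S,4aR,5R,8R,8aS)-8-hydroxy-5-(hydroxymethyl)-4a,8-dimethyldecahydronaphthalen-2-yl]propan-2-ol | OC[C@@H]1CC[C@@](C)(O)[C@H]2C[C@@H](C(C)(C)O)CC[C@]12C | intermediate
15 | (1R,4R,4aS,6S,8aS)-4-hydroxy-6-(2-hydroxypropan-2-yl)-4,8a-dimethyldecahydronaphthalene-1-carbaldehyde | O=C[C@@H]1CC[C@@](C)(O)[C@H]2C[C@@H](C(C)(C)O)CC[C@]12C | intermediate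
16 | dimethyl (2-oxopropyl)phosphonate | COP(=O)(CC(C)=O)OC | starting material
17 | (3E)-4-[(1S,4R,4aS,6S,8aR)-4-hydroxy-6-(2-hydroxypropan-2-yl)-4,8a-dimethyldecahydronaphthalen-1-yl]but-3-en-2-one | CC(=O)/C=C/[C@@H]1CC[C@@](C)(O)[C@H]2C[C@@H](C(C)(C)O)CC[C@]12C | intermediate
18 | 1,3,5-tris(benzyloxy)benzene | c1c(OCc2ccccc2)cc(OCc2ccccc2)cc1OCc1ccccc1 | starting material
19 | 2-bromo-1,3,5-tris(benzyloxy)benzene | Brc1c(OCc2ccccc2)cc(OCc2ccccc2)cc1OCc1ccccc1 | intermediate
20 | (4R)-4-[(1S,4R,4aS,6S,8aR)-4-hydroxy-6-(2-hydroxypropan-2-yl)-4,8a-dimethyldecahydronaphthalen-1-yl]-4-[2,4,6-tris(benzyloxy)phenyl]butan-2-one | CC(=O)C[C@@H](c1c(OCc2ccccc2)cc(OCc2ccccc2)cc1OCc1ccccc1)[C@@H]1CC[C@@](C)(O)[C@H]2C[C@@H](C(C)(C)O)CC[C@]12C | intermediate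
21 | (4R)-4-[3,5-dibromo-2,4,6-tris(benzyloxy)phenyl]-4-[(1S,4R,4aS,6S,8aR)-4-hydroxy-6-(2-hydroxypropan-2-yl)-4,8a-dimethyldecahydronaphthalen-1-yl]butan-2-one | CC(=O)C[C@@H](c1c(OCc2ccccc2)c(Br)c(OCc2ccccc2)c(Br)c1OCc1ccccc1)[C@@H]1CC[C@@](C)(O)[C@H]2C[C@@H](C(C)(C)O)CC[C@]12C | intermediate
22 | 2-[(2S,4aR,5S,8R,8aS)-5-{(1R)-1-[3,5-dibromo-2,4,6-tris(benzyloxy)phenyl]-3-methylbut-3-en-1-yl}-8-hydroxy-4a,8-dimethyldecahydronaphthalen-2-yl]propan-2-ol | CC(=C)C[C@@H](c1c(OCc2ccccc2)c(Br)c(OCc2ccccc2)c(Br)c1OCc1ccccc1)[C@@H]1CC[C@@](C)(O)[C@H]2C[C@@H](C(C)(C)O)CC[C@]12C | intermediate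
23 | dilithium dialkoxide of the 3,5-dilithioarene derived from 22 | CC(=C)C[C@@H](c1c(OCc2ccccc2)c([Li])c(OCc2ccccc2)c([Li])c1OCc1ccccc1)[C@@H]1CC[C@@](C)(O[Li])[C@H]2C[C@@H](C(C)(C)O[Li])CC[C@]12C | intermediate (not isolated)
24 | 5-{(1R)-1-[(1S,4R,4aS,6S,8aR)-4-hydroxy-6-(2-hydroxypropan-2-yl)-4,8a-dimethyldecahydronaphthalen-1-yl]-3-methylbut-3-en-1-yl}-2,4,6-tris(benzyloxy)benzene-1,3-dicarbaldehyde | CC(=C)C[C@@H](c1c(OCc2ccccc2)c(C=O)c(OCc2ccccc2)c(C=O)c1OCc1ccccc1)[C@@H]1CC[C@@](C)(O)[C@H]2C[C@@H](C(C)(C)O)CC[C@]12C | intermediate
25 | 5-{(1R)-1-[(1S,4R,4aS,6S,8aR)-4-hydroxy-6-(2-hydroxypropan-2-yl)-4,8a-dimethyldecahydronaphthalen-1-yl]-3-methylbutyl}-2,4,6-trihydroxybenzene-1,3-dicarbaldehyde | CC(C)C[C@@H](c1c(O)c(C=O)c(O)c(C=O)c1O)[C@@H]1CC[C@@](C)(O)[C@H]2C[C@@H](C(C)(C)O)CC[C@]12C | target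

## Step count and least certain steps

Total step count: 17 (16 on the main line plus the one-step preparation of 19). Longest linear sequence: 16 steps (steps 1–11 and 13–17).

**Step 7 (key step).**
- What may go wrong: the methoxide equilibration may show too little bias for the trans ring fusion, because the trans isomer has to carry the C1 side chain axial, so much C5 epimer would remain. Slow methyl transfer to the hindered β-carbon is the second concern.
- Fallback: it sets out from the C5-epimeric mixture that contains 12 and fixes the ring fusion kinetically.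
  - Soft enolisation under equilibrating conditions (TMSCl, NaI, Et3N, MeCN) should convert both epimers into the more substituted silyl enol ether methyl (2S,4aR,5R)-5-[(benzyloxy)methyl]-4a-methyl-8-(trimethylsilyloxy)-1,2,3,4,4a,5,6,7-octahydronaphthalene-2-carboxylate F1.
  - Saegusa–Ito oxidation (Pd(OAc)2, MeCN) would give the enone methyl (2S,4aR,5R)-5-[(benzyloxy)methyl]-4a-methyl-8-oxo-2,3,4,4a,5,6,7,8-octahydronaphthalene-2-carboxylate F2.
  - Hydrogenation (H2, Pd/C, EtOAc) should add to the C5=C6 double bond from the face opposite the angular methyl, as 5-ene steroids do, and also cleave the benzyl ether. The product would be the trans-fused methyl (2S,4aR,5R,8aS)-5-(hydroxymethyl)-4a-methyl-8-oxodecahydronaphthalene-2-carboxylate F3.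
  - MeMgBr/CeCl3 as in step 8 then converts F3 directly into 14, where the route is rejoined.

**Step 6.**
- What may go wrong: slow turnover or loss of branched selectivity of the alkoxycarbonylation on a substrate whose enone can compete for the palladium hydride, and possible erosion of the γ-stereocentre on prolonged exposure to the acidic medium.
- Fallback: from 9, Markovnikov addition of HI generated in situ (NaI, TMSCl, H2O, MeCN) gives the vinyl iodide (4R)-4-[(benzyloxy)methyl]-3-(3-iodobut-3-en-1-yl)cyclohex-2-en-1-one F4. Its alkoxycarbonylation under neutral to basic conditions (PdCl2(PPh3)2, CO at 1 atm, Et3N, MeOH) returns to 10.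

**Step 13.**
- What may go wrong: poor facial selectivity at C9′, or sluggish transfer of the doubly ortho-substituted aryl group to a β-carbon that adjoins the crowded C1.
- Fallback: from 17, an iminium-catalysed asymmetric Friedel–Crafts conjugate addition of 3,5-bis(benzyloxy)phenol is used, with a 9-amino-9-deoxy-epi-cinchona alkaloid and an acid co-catalyst. The pseudoenantiomeric catalyst is chosen for the matched case, so reagent control reinforces or overrides the substrate bias. The product is (4R)-4-[2,4-bis(benzyloxy)-6-hydroxyphenyl]-4-[(1S,4R,4aS,6S,8aR)-4-hydroxy-6-(2-hydroxypropan-2-yl)-4,8a-dimethyldecahydronaphthalen-1-yl]butan-2-one F5. O-Benzylation (BnBr, K2CO3, acetone) returns to 20; by symmetry, attack ortho or para to the free hydroxyl leads to the same 20.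

**Step 16.**
- What may go wrong: incomplete second bromine–lithium exchange, or anion translocation from the aryllithium to a benzylic OCH2 position followed by rearrangement, which would give monoaldehyde or rearranged material.
- Fallback: it sets out from 22 and returns at 25.
  - Homogeneous hydrogenation (RhCl(PPh3)3, H2) saturates only the alkene and gives 2-[(2S,4aR,5S,8R,8aS)-5-{(1R)-1-[3,5-dibromo-2,4,6-tris(benzyloxy)phenyl]-3-methylbutyl}-8-hydroxy-4a,8-dimethyldecahydronaphthalen-2-yl]propan-2-ol F6.
  - Double Suzuki–Miyaura vinylation (potassium vinyltrifluoroborate, Pd(OAc)2, SPhos, K3PO4, toluene/H2O) gives the 3,5-divinyl compound F7.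
  - Oxidative cleavage (OsO4 cat., NaIO4, 2,6-lutidine) gives 5-{(1R)-1-[(1S,4R,4aS,6S,8aR)-4-hydroxy-6-(2-hydroxypropan-2-yl)-4,8a-dimethyldecahydronaphthalen-1-yl]-3-methylbutyl}-2,4,6-tris(benzyloxy)benzene-1,3-dicarbaldehyde F8.
  - Hydrogenolysis (H2, Pd/C) of F8 gives 25.

**Step 17.**
- What may go wrong: over-reduction of the formyl groups, which are still ordinary benzaldehydes before the neighbouring phenols are released, in competition with debenzylation.
- Fallback: from 24, chelation-assisted debenzylation with MgBr2·OEt2 (toluene/Et2O) is used; every benzyloxy group is ortho to a formyl group. It gives 5-{(1R)-1-[(1S,4R,4aS,6S,8aR)-4-hydroxy-6-(2-hydroxypropan-2-yl)-4,8a-dimethyldecahydronaphthalen-1-yl]-3-methylbut-3-en-1-yl}-2,4,6-trihydroxybenzene-1,3-dicarbaldehyde F9. Selective alkene hydrogenation (RhCl(PPh3)3, H2) then gives 25.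

## Further compounds

F1 | step 7 | methyl (2S,4aR,5R)-5-[(benzyloxy)methyl]-4a-methyl-8-(trimethylsilyloxy)-1,2,3,4,4a,5,6,7-octahydronaphthalene-2-carboxylate | c1ccccc1COC[C@@H]1CCC(O[Si](C)(C)C)=C2C[C@@H](C(=O)OC)CC[C@]12C
F2 | step 7 | methyl (2S,4aR,5R)-5-[(benzyloxy)methyl]-4a-methyl-8-oxo-2,3,4,4a,5,6,7,8-octahydronaphthalene-2-carboxylate | c1ccccc1COC[C@@H]1CCC(=O)C2=C[C@@H](C(=O)OC)CC[C@]12C
F3 | step 7 | methyl (2S,4aR,5R,8aS)-5-(hydroxymethyl)-4a-methyl-8-oxodecahydronaphthalene-2-carboxylate | OC[C@@H]1CCC(=O)[C@H]2C[C@@H](C(=O)OC)CC[C@]12C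
F4 | step 6 | (4R)-4-[(benzyloxy)methyl]-3-(3-iodobut-3-en-1-yl)cyclohex-2-en-1-one | O=C1C=C(CCC(I)=C)[C@H](COCc2ccccc2)CC1
F5 | step 13 | (4R)-4-[2,4-bis(benzyloxy)-6-hydroxyphenyl]-4-[(1S,4R,4aS,6S,8aR)-4-hydroxy-6-(2-hydroxypropan-2-yl)-4,8a-dimethyldecahydronaphthalen-1-yl]butan-2-one | CC(=O)C[C@@H](c1c(O)cc(OCc2ccccc2)cc1OCc1ccccc1)[C@@H]1CC[C@@](C)(O)[C@H]2C[C@@H](C(C)(C)O)CC[C@]12C
F6 | step 16 | 2-[(2S,4aR,5S,8R,8aS)-5-{(1R)-1-[3,5-dibromo-2,4,6-tris(benzyloxy)phenyl]-3-methylbutyl}-8-hydroxy-4a,8-dimethyldecahydronaphthalen-2-yl]propan-2-ol | CC(C)C[C@@H](c1c(OCc2ccccc2)c(Br)c(OCc2ccccc2)c(Br)c1OCc1ccccc1)[C@@H]1CC[C@@](C)(O)[C@H]2C[C@@H](C(C)(C)O)CC[C@]12C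
F7 | step 16 | 2-[(2S,4aR,5S,8R,8aS)-5-{(1R)-1-[3,5-diethenyl-2,4,6-tris(benzyloxy)phenyl]-3-methylbutyl}-8-hydroxy-4a,8-dimethyldecahydronaphthalen-2-yl]propan-2-ol | CC(C)C[C@@H](c1c(OCc2ccccc2)c(C=C)c(OCc2ccccc2)c(C=C)c1OCc1ccccc1)[C@@H]1CC[C@@](C)(O)[C@H]2C[C@@H](C(C)(C)O)CC[C@]12C
F8 | step 16 | 5-{(1R)-1-[(1S,4R,4aS,6S,8aR)-4-hydroxy-6-(2-hydroxypropan-2-yl)-4,8a-dimethyldecahydronaphthalen-1-yl]-3-methylbutyl}-2,4,6-tris(benzyloxy)benzene-1,3-dicarbaldehyde | CC(C)C[C@@H](c1c(OCc2ccccc2)c(C=O)c(OCc2ccccc2)c(C=O)c1OCc1ccccc1)[C@@H]1CC[C@@](C)(O)[C@H]2C[C@@H](C(C)(C)O)CC[C@]12C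
F9 | step 17 | 5-{(1R)-1-[(1S,4R,4aS,6S,8aR)-4-hydroxy-6-(2-hydroxypropan-2-yl)-4,8a-dimethyldecahydronaphthalen-1-yl]-3-methylbut-3-en-1-yl}-2,4,6-trihydroxybenzene-1,3-dicarbaldehyde | CC(=C)C[C@@H](c1c(O)c(C=O)c(O)c(C=O)c1O)[C@@H]1CC[C@@](C)(O)[C@H]2C[C@@H](C(C)(C)O)CC[C@]12C
A1 | alternative 1 | trans-fused bicyclic tert-butyldimethylsilyl enol ether with the C1 methyl ester and the triethylsilyl-protected C7 carbinol | COC(=O)[C@@H]1CC=C(O[Si](C)(C)C(C)(C)C)[C@H]2C[C@@H](C(C)(C)O[Si](CC)(CC)CC)CC[C@]12C
A2 | alternative 1 | acyclic triene: methyl (2Z)-3-methyl-enoate tethered to a (Z)-2-silyloxy-1,3-diene through the C7 stereocentre | COC(=O)/C=C(/C)CC[C@@H](C/C=C(\O[Si](C)(C)C(C)(C)C)C=C)C(C)(C)O[Si](CC)(CC)CC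
A3 | alternative 2 | 2-alkyl-5-benzyloxy-3-(triisopropylsilyloxy)phenol carrying the bis(triethylsilyl)-protected eudesmane | CC(C)C[C@@H](c1c(O)cc(OCc2ccccc2)cc1O[Si](C(C)C)(C(C)C)C(C)C)[C@@H]1CC[C@@](C)(O[Si](CC)(CC)CC)[C@H]2C[C@@H](C(C)(C)O[Si](CC)(CC)CC)CC[C@]12C
A4 | alternative 2 | triisopropylsiloxyalkyne on C9′ of the bis(triethylsilyl)-protected eudesmane | CC(C)C[C@@H](C#CO[Si](C(C)C)(C(C)C)C(C)C)[C@@H]1CC[C@@](C)(O[Si](CC)(CC)CC)[C@H]2C[C@@H](C(C)(C)O[Si](CC)(CC)CC)CC[C@]12C
A5 | alternative 2 | 3-(benzyloxy)cyclobut-2-en-1-one | O=C1C=C(OCc2ccccc2)C1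
A6 | alternative 3 | bicyclic ethyl enol ether with the C1 isovaleryl group, the angular methyl and the C7 isopropenyl group | CC(C)CC(=O)[C@@H]1CCC(OCC)=C2C[C@@H](C(C)=C)CC[C@]12C
A7 | alternative 3 | (5S)-1-(1-ethoxyethenyl)-2-methyl-5-(prop-1-en-2-yl)cyclohex-1-ene | C=C(OCC)C1=C(C)CC[C@H](C(C)=C)C1
A8 | alternative 3 | 5-methylhex-1-en-3-one | C=CC(=O)CC(C)C
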